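**Retrosynthetic overview**

1. Target 19 is ring A (cyclohexa-2,4-dienone C3a–C7a, quaternary C5 carrying allyl and OMe) fused to ring B (dihydrofuran O1–C2–C3, 2-aryl and 3-methyl trans). The last bond cut is C5–allyl, giving the aromatic 6-hydroxy-5-methoxy dihydrobenzofuran 17 (oxidative dearomatisation with allylsilane capture at C5).
2. Key disconnection, ring B by [4+1]: O1–C7a–C3a–C3 (with its methyl) is the heterodiene of an ortho-quinone methide (from sulfone 7), and C2 with its 3,4,5-trimethoxyphenyl group is the carbon of a benzylic sulfonium ylide (from the C2-symmetric thiolanium salt 12). The C2–C3 and then the O1–C2 bond are formed, and C2 and C3 are set.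
3. Sulfone 7 comes from isovanillin (O6 carried as an allyl ether; Dakin oxidation, ortho-formylation, MeMgBr, sulfination). Salt 12 comes from (2R,5R)-hexane-2,5-diol (via (2S,5S)-2,5-dimethylthiolane) and 3,4,5-trimethoxybenzyl bromide.
4. Ring order: ring A is aromatic from the start, ring B is closed in step 9, ring A is dearomatised in step 11.

Key step: step 9

Remark: benzofuran numbering (O1, C2, C3, C3a, C4–C7, C7a) is used throughout; ring A is the six-membered carbocycle, ring B the five-membered oxygen ring.

Assumption: the quinone methide is taken to attack the thiolanium benzylide on the same face as aldehydes do. The (2R,5R) sulfide is known to lead to (S,S)-stilbene oxide, and in a 2-aryl-2,3-dihydrobenzofuran the CIP ranks of the aryl group and the new carbon neighbour are exchanged, so the (2S,5S) sulfide is used for the 2S,3S series. The antipodal diol would be used if the sense proved opposite.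

Remark: the C6 oxygen is carried as an allyl ether because it tolerates the acidic sulfination and is removed under neutral conditions.

**Route**

Step 1
Reactants: 1 isovanillin (3-hydroxy-4-methoxybenzaldehyde)
Product: 2 3-(allyloxy)-4-methoxybenzaldehyde
Conditions: allyl bromide, K2CO3, DMF, rt
Reagents that add atoms: allyl bromide, C=CCBr
Why: Williamson etherification of the phenoxide; the allyl ether should survive peracid (short exposure), Grignard reagent, sulfinic acid and carbonate.

Step 2
Reactants: 2 3-(allyloxy)-4-methoxybenzaldehyde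
Product: 4 3-(allyloxy)-4-methoxyphenol, via aryl formate 3 (not isolated)
Conditions: mCPBA, CH2Cl2, 0 °C to rt; then K2CO3 (cat.), MeOH, rt
Reagents that add atoms: mCPBA (3-chloroperoxybenzoic acid), O=C(OO)c1cccc(Cl)c1
Why: Baeyer–Villiger (Dakin-type) oxidation in which the electron-rich aryl group migrates in preference to hydride, followed by methanolysis of the formate; the aldehyde should be oxidised much faster than the allyl ether alkene is epoxidised.

Step 3
Reactants: 4 3-(allyloxy)-4-methoxyphenol
Product: 5 4-(allyloxy)-2-hydroxy-5-methoxybenzaldehyde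
Conditions: MgCl2, Et3N, (CH2O)n, MeCN, reflux
Reagents that add atoms: paraformaldehyde (formaldehyde), C=O
Why: magnesium-mediated ortho-formylation of a phenol (Casnati–Skattebøl), in which the magnesium phenoxide delivers formaldehyde to the ortho carbon and a second formaldehyde oxidises the benzylic alkoxide; the ortho carbon para to the allyloxy group is the less hindered and more activated one, the other being flanked by two oxygens.

Step 4
Reactants: 5 4-(allyloxy)-2-hydroxy-5-methoxybenzaldehyde
Product: 6 5-(allyloxy)-2-(1-hydroxyethyl)-4-methoxyphenol (racemic)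
Conditions: MeMgBr (3 equiv), THF, 0 °C
Reagents that add atoms: methylmagnesium bromide, C[Mg]Br
Why: Grignard addition to the aldehyde after deprotonation of the phenol; the new centre is racemic and is erased in step 9, and the labile diol is taken on without storage.

Step 5
Reactants: 6 5-(allyloxy)-2-(1-hydroxyethyl)-4-methoxyphenol
Product: 7 5-(allyloxy)-4-methoxy-2-(1-tosylethyl)phenol (racemic)
Conditions: p-TolSO2H (1.5 equiv), CH2Cl2, rt
Reagents that add atoms: p-toluenesulfinic acid, Cc1ccc(cc1)S(=O)O
Why: acid-promoted SN1-type substitution of an ortho-hydroxybenzylic alcohol, in which the ortho-hydroxy, para-allyloxy benzylic position ionises readily and the sulfinate is captured at sulfur to give the sulfone.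

Step 6
Reactants: 8 (2R,5R)-hexane-2,5-diol
Product: 9 (2R,5R)-hexane-2,5-diyl dimethanesulfonate
Conditions: MsCl, Et3N, CH2Cl2, −20 to 0 °C
Reagents that add atoms: methanesulfonyl chloride, CS(=O)(=O)Cl
Why: O-sulfonylation of both secondary alcohols, which does not touch the C–O bonds and so retains both centres.

Step 7
Reactants: 9 (2R,5R)-hexane-2,5-diyl dimethanesulfonate
Product: 10 (2S,5S)-2,5-dimethylthiolane
Conditions: Na2S·9H2O, DMSO, rt
Reagents that add atoms: sodium sulfide, [Na+].[Na+].[S-2]
Why: double SN2 displacement by sulfide (intermolecular, then 5-exo-tet), which inverts both centres and gives the trans (2S,5S) thiolane.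

Step 8
Reactants: 10 (2S,5S)-2,5-dimethylthiolane; 11 3,4,5-trimethoxybenzyl bromide
Product: 12 (2S,5S)-2,5-dimethyl-1-(3,4,5-trimethoxybenzyl)thiolan-1-ium tetrafluoroborate
Conditions: AgBF4, acetone, rt, dark
Reagents that add atoms: silver tetrafluoroborate, [Ag+].F[B-](F)(F)F
Why: S-alkylation of the sulfide by the benzylic bromide, driven by precipitation of AgBr; the two lone pairs of the C2-symmetric sulfide are homotopic, so a single sulfonium salt should form.

Step 9
Reactants: 7 5-(allyloxy)-4-methoxy-2-(1-tosylethyl)phenol; 12 (2S,5S)-2,5-dimethyl-1-(3,4,5-trimethoxybenzyl)thiolan-1-ium tetrafluoroborate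
Product: 16 (2S,3S)-6-(allyloxy)-5-methoxy-3-methyl-2-(3,4,5-trimethoxyphenyl)-2,3-dihydrobenzofuran, via ortho-quinone methide 13 (not isolated), via sulfonium ylide 14 (not isolated), via betaine 15 (not isolated)
Conditions: Cs2CO3 (3 equiv), CH2Cl2, −20 °C to rt; 7 added slowly to 12 (1.5 equiv) and base
Reagents that add atoms: none
Why: Cs2CO3 turns 7 into its phenoxide, which expels p-toluenesulfinate to give the E-configured ortho-quinone methide 13 (the racemic centre of 7 is erased), and it deprotonates 12 to the benzylide 14; the ylide carbon adds to the methide carbon (C2–C3 bond) to give the rearomatised phenoxide–sulfonium betaine 15, whose oxygen displaces the sulfide at C2 with inversion (O1–C2 bond). The closest known reaction type is the base-mediated [4+1] annulation of 2-(1-tosylalkyl)phenols with sulfonium salts to trans-2,3-dihydrobenzofurans, combined with the benzylide chemistry of C2-symmetric 2,5-dimethylthiolanium salts known from aldehyde epoxidation. Ring B is closed by a 5-exo-tet substitution, the C2–C3 bond being formed intermolecularly beforehand. C2 is controlled by the sulfide: in the ylide the aryl group lies syn to the sulfur lone pair and the ring methyl cis to the ylide carbon blocks one face, so attack on the open face followed by invertive closure should give 2S with the (2S,5S) sulfide; C3 follows from an open addition transition state that keeps the ylide aryl and the methide methyl apart and leads, after inversion at C2, to the trans (3S) ring. The step needs conjugate addition to outrun the hydrogen shift of 13 to a vinylphenol and self-condensation, which the electron-rich ring (para allyloxy donor, easy sulfinate loss at low temperature) and slow generation of 13 in an excess of ylide should secure. The sulfide is released and can be recovered for step 8.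

Step 10
Reactants: 16 (2S,3S)-6-(allyloxy)-5-methoxy-3-methyl-2-(3,4,5-trimethoxyphenyl)-2,3-dihydrobenzofuran
Product: 17 (2S,3S)-5-methoxy-3-methyl-2-(3,4,5-trimethoxyphenyl)-2,3-dihydrobenzofuran-6-ol
Conditions: Pd(PPh3)4 (5 mol %), morpholine, THF, rt
Reagents that add atoms: none
Why: Tsuji–Trost deallylation, in which zerovalent palladium ionises the aryl allyl ether and morpholine traps the allyl group; the neutral conditions should leave the benzylic C2–O1 ether, the methyl ethers and both stereocentres untouched.

Step 11
Reactants: 17 (2S,3S)-5-methoxy-3-methyl-2-(3,4,5-trimethoxyphenyl)-2,3-dihydrobenzofuran-6-ol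
Product: 19 (2S,3S,5R)-5-allyl-5-methoxy-3-methyl-2-(3,4,5-trimethoxyphenyl)-2,3-dihydrobenzofuran-6(5H)-one, via phenoxenium ion 18 (not isolated)
Conditions: PhI(OAc)2 (1.05 equiv), allylSiMe3 (5 equiv), (CF3)2CHOH/CH2Cl2, −20 °C; cold aq. NaHCO3 quench; chromatographic separation of the C5 epimers
Reagents that add atoms: allyltrimethylsilane, C=CC[Si](C)(C)C
Why: Proposed new method: the trivalent iodine reagent oxidises the phenol by two electrons to the 2-methoxyphenoxenium ion 18, whose positive charge is best stabilised at the methoxy-bearing C5 (methoxy-oxocarbenium form), so allyltrimethylsilane should add there and lose silicon (Hosomi–Sakurai), leaving the dienone stabilised as a vinylogous ester through O1–C7a=C7–C6=O; the closest known reactions are the oxidative Hosomi–Sakurai allylation of para-alkylphenols with PhI(OAc)2 in (CF3)2CHOH and the iodane-mediated substitution of 2-alkoxynaphthols by allylsilanes at the alkoxy-bearing carbon, and the formation of ortho-quinone monoketals from 2-methoxyphenols in methanol shows the same site preference; C5 is created here without reliable substrate control (C2 and C3 are remote), so both C5 epimers are expected and the 5R epimer (allyl cis to the C2 aryl group) is isolated by chromatography.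

**Compound list**

1 | isovanillin (3-hydroxy-4-methoxybenzaldehyde) | COc1ccc(C=O)cc1O | starting material
2 | 3-(allyloxy)-4-methoxybenzaldehyde | C=CCOc1cc(C=O)ccc1OC | intermediate
3 | 3-(allyloxy)-4-methoxyphenyl formate | C=CCOc1cc(OC=O)ccc1OC | intermediate
4 | 3-(allyloxy)-4-methoxyphenol | C=CCOc1cc(O)ccc1OC | intermediate
5 | 4-(allyloxy)-2-hydroxy-5-methoxybenzaldehyde | C=CCOc1cc(O)c(C=O)cc1OC | intermediate
6 | 5-(allyloxy)-2-(1-hydroxyethyl)-4-methoxyphenol (racemic) | C=CCOc1cc(O)c(C(C)O)cc1OC | intermediate
7 | 5-(allyloxy)-4-methoxy-2-(1-tosylethyl)phenol (racemic) | C=CCOc1cc(O)c(C(C)S(=O)(=O)c2ccc(C)cc2)cc1OC | intermediate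
8 | (2R,5R)-hexane-2,5-diol | C[C@@H](O)CC[C@@H](C)O | starting material
9 | (2R,5R)-hexane-2,5-diyl dimethanesulfonate | C[C@@H](OS(C)(=O)=O)CC[C@@H](C)OS(C)(=O)=O | intermediate
10 | (2S,5S)-2,5-dimethylthiolane | C[C@H]1CC[C@H](C)S1 | intermediate
11 | 3,4,5-trimethoxybenzyl bromide | COc1cc(CBr)cc(OC)c1OC | starting material
12 | (2S,5S)-2,5-dimethyl-1-(3,4,5-trimethoxybenzyl)thiolan-1-ium tetrafluoroborate | C[C@H]1CC[C@H](C)[S+]1Cc1cc(OC)c(OC)c(OC)c1.F[B-](F)(F)F | intermediate
13 | (6E)-3-(allyloxy)-6-ethylidene-4-methoxycyclohexa-2,4-dien-1-one (ortho-quinone methide) | C/C=C1\C=C(OC)C(OCC=C)=CC1=O | intermediate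
14 | (2S,5S)-2,5-dimethylthiolan-1-ium (3,4,5-trimethoxyphenyl)methylide | C[C@H]1CC[C@H](C)[S+]1[CH-]c1cc(OC)c(OC)c(OC)c1 | intermediate
15 | 5-(allyloxy)-2-[(1R,2S)-1-[(2S,5S)-2,5-dimethylthiolan-1-ium-1-yl]-1-(3,4,5-trimethoxyphenyl)propan-2-yl]-4-methoxyphenolate (betaine) | C[C@@H](c1cc(OC)c(OCC=C)cc1[O-])[C@H](c1cc(OC)c(OC)c(OC)c1)[S+]1[C@@H](C)CC[C@@H]1C | intermediate
16 | (2S,3S)-6-(allyloxy)-5-methoxy-3-methyl-2-(3,4,5-trimethoxyphenyl)-2,3-dihydrobenzofuran | COc1cc2c(cc1OCC=C)O[C@H](c1cc(OC)c(OC)c(OC)c1)[C@H]2C | intermediate
17 | (2S,3S)-5-methoxy-3-methyl-2-(3,4,5-trimethoxyphenyl)-2,3-dihydrobenzofuran-6-ol | COc1cc2c(cc1O)O[C@H](c1cc(OC)c(OC)c(OC)c1)[C@H]2C | intermediate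
18 | (2S,3S)-5-methoxy-3-methyl-6-oxo-2-(3,4,5-trimethoxyphenyl)-2,3-dihydro-6H-benzofuran-5-ylium acetate (phenoxenium ion, drawn as the C5 methoxy-oxocarbenium form) | C[O+]=C1C=C2C(=CC1=O)O[C@H](c1cc(OC)c(OC)c(OC)c1)[C@H]2C.CC(=O)[O-] | intermediate
19 | (2S,3S,5R)-5-allyl-5-methoxy-3-methyl-2-(3,4,5-trimethoxyphenyl)-2,3-dihydrobenzofuran-6(5H)-one | C=CC[C@@]1(OC)C=C2C(=CC1=O)O[C@H](c1cc(OC)c(OC)c(OC)c1)[C@H]2C | target

**Step count**

Total step count: 11. Longest linear sequence: 8 (steps 1–5, 9, 10, 11).

**Steps most likely to fail**

1. Step 11. The allylsilane may be captured at C3a (para) or C7 instead of C5, the electron-rich aryl ring may be over-oxidised, the C2–O1 bond of the product may ionise in the acidic fluoroalcohol medium, and the lack of facial control at C5 costs the material that ends as the 5S epimer. Fallback by known chemistry, setting out from 17 and returning at 19: oxidative demethylation of the 2-methoxyphenol with NaIO4 in aqueous MeCN should give the ortho-quinone (2S,3S)-3-methyl-2-(3,4,5-trimethoxyphenyl)-2,3-dihydrobenzofuran-5,6-dione F1. A preformed allylindium reagent (In powder, allyl bromide, DMF, then F1 at 0 °C) should add 1,2 to the C5 carbonyl, because the C6 carbonyl is deactivated as a vinylogous ester through O1–C7a=C7. After chromatographic separation from its C5 epimer this gives (2S,3S,5R)-5-allyl-5-hydroxy-3-methyl-2-(3,4,5-trimethoxyphenyl)-2,3-dihydrobenzofuran-6(5H)-one F2. Methylation of the tertiary alcohol with MeI and Ag2O in CH2Cl2 then gives 19.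

2. Step 9. Facial discrimination at the hindered, electron-rich benzylide may be poor, ylide formation may be slow, and the quinone methide may be lost by hydrogen shift to a vinylphenol before it is trapped. Fallback, setting out from 7 and 11 and returning at 16: 11 is alkylated onto tetrahydrothiophene (AgBF4, acetone) to give the unhindered achiral salt 1-(3,4,5-trimethoxybenzyl)thiolan-1-ium tetrafluoroborate F3. The same Cs2CO3 annulation with 7 should then give racemic trans-6-(allyloxy)-5-methoxy-3-methyl-2-(3,4,5-trimethoxyphenyl)-2,3-dihydrobenzofuran F4. This is resolved by preparative HPLC on a cellulose tris(3,5-dimethylphenylcarbamate) phase, so that absolute configuration comes from resolution instead of reagent control, and the 2S,3S enantiomer is 16.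

3. Step 5. The isolated diol 6 may dehydrate or self-condense through its benzylic cation before the sulfinate captures it. Fallback, setting out from 4 and returning at 7: phenol 4, acetaldehyde and sodium p-toluenesulfinate (TolSO2Na) are combined in HCO2H/H2O at rt. The phenol is hydroxyalkylated at the same ortho carbon in the presence of excess sulfinate and the sulfone should precipitate, so that 5 and 6 are bypassed; new compounds on the way: none F0.

**Further compounds**

F1 | step 11 | (2S,3S)-3-methyl-2-(3,4,5-trimethoxyphenyl)-2,3-dihydrobenzofuran-5,6-dione | O=C1C=C2C(=CC1=O)O[C@H](c1cc(OC)c(OC)c(OC)c1)[C@H]2C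
F2 | step 11 | (2S,3S,5R)-5-allyl-5-hydroxy-3-methyl-2-(3,4,5-trimethoxyphenyl)-2,3-dihydrobenzofuran-6(5H)-one | C=CC[C@@]1(O)C=C2C(=CC1=O)O[C@H](c1cc(OC)c(OC)c(OC)c1)[C@H]2C
F3 | step 9 | 1-(3,4,5-trimethoxybenzyl)thiolan-1-ium tetrafluoroborate | COc1cc(C[S+]2CCCC2)cc(OC)c1OC.F[B-](F)(F)F
F4 | step 9 | racemic trans-6-(allyloxy)-5-methoxy-3-methyl-2-(3,4,5-trimethoxyphenyl)-2,3-dihydrobenzofuran (both enantiomers) | COc1cc2c(cc1OCC=C)O[C@H](c1cc(OC)c(OC)c(OC)c1)[C@H]2C.COc1cc2c(cc1OCC=C)O[C@@H](c1cc(OC)c(OC)c(OC)c1)[C@@H]2C
F0 | step 5 | none | none
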